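**Retrosynthetic overview**

1. Target numbering (decalin): C1 carries the propanoic acid chain, C2 is the ketone, C4a the ring-fusion CH, C5 the quaternary carbon with methyl and arylmethyl, C6 the CH–CH3, C8a the angular C–CH3; ring A = C1–C4, C4a, C8a; ring B = C4a–C8a.
2. The strategy rests on the C4a–C5 bond of ring B, with C6–C7 as a latent alkene: both arise in one Ireland–Claisen ring contraction of a 6-alkenyl δ-lactone whose C-4 is the future C8a, so ring B is formed first.
3. The lactone comes from anti addition of Me2CuLi to a 4-substituted 5,6-dihydropyran-2-one (sets C8a against the carbinol). That lactone is closed by an intramolecular Horner–Wadsworth–Emmons reaction of a 1,5-anti boron aldol adduct; the 2-oxopropyl arm travels as an (S)-2-benzyloxypropyl group that also controls the carbinol.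
4. The (Z)-tetrasubstituted enal for the aldol is built from but-2-yn-1-ol by anti-carbomagnesiation/iodination, allylic arylation and formylation.
5. After the key step: acid to alcohol, hydroxyl-directed hydrogenation (C6), oxidation and aldol condensation close ring A; α′-allylation, conjugate reduction, hydroboration–oxidation and aryl ether cleavage complete the target.

Key step: step 14

Assumption: the C1 centre α to the ketone (side chain equatorial, cis to the C8a methyl) is taken to be the thermodynamically preferred epimer and is therefore fixed by base equilibration; β denotes the face of the C8a methyl group, α the opposite face.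

**Route**

Step 1
Reactants: 1 4-methoxy-2-methylphenol
Product: 2 2-bromo-4-methoxy-6-methylphenol
Conditions: NBS, MeCN, 0 °C
Reagents that add atoms: N-bromosuccinimide, O=C1CCC(=O)N1Br
Why: Electrophilic aromatic bromination, directed by the hydroxyl group to its only free ortho position (the para position carries the methoxy group).

Step 2
Reactants: 2 2-bromo-4-methoxy-6-methylphenol
Product: 3 1-bromo-2,5-dimethoxy-3-methylbenzene
Conditions: MeI, K2CO3, acetone, reflux
Reagents that add atoms: iodomethane, CI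
Why: Williamson O-methylation of the phenoxide.

Step 3
Reactants: 4 but-2-yn-1-ol
Product: 6 (2Z)-3-iodo-2-methylbut-2-en-1-ol, via cyclic alkenylmagnesium alkoxide 5 (not isolated)
Conditions: MeMgBr (2.5 equiv), CuI (10 mol%), THF, 0 °C → rt; then I2, −78 → 0 °C
Reagents that add atoms: methylmagnesium bromide, C[Mg]Br; iodine, II
Why: Copper-catalysed anti-carbomagnesiation of the propargylic alkoxide places methyl on the proximal and magnesium on the distal alkyne carbon in a five-membered chelate, so iodinolysis with retention should give the alkene with CH2OH cis to iodine.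

Step 4
Reactants: 6 (2Z)-3-iodo-2-methylbut-2-en-1-ol
Product: 7 (2Z)-1-bromo-3-iodo-2-methylbut-2-ene
Conditions: PBr3, Et2O, 0 °C
Reagents that add atoms: phosphorus tribromide, BrP(Br)Br
Why: Conversion of the primary allylic alcohol into the bromide by substitution at the CH2 carbon, which leaves the alkenyl iodide and the alkene geometry untouched.

Step 5
Reactants: 3 1-bromo-2,5-dimethoxy-3-methylbenzene; 7 (2Z)-1-bromo-3-iodo-2-methylbut-2-ene
Product: 9 1-[(2Z)-3-iodo-2-methylbut-2-en-1-yl]-2,5-dimethoxy-3-methylbenzene, via arylmagnesium bromide 8 (not isolated)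
Conditions: Mg, THF, 50 °C; then 7, Li2CuCl4 (3 mol%), THF, −20 → 0 °C
Reagents that add atoms: none
Why: Grignard formation and copper-catalysed coupling with the primary allylic bromide at its α carbon (the γ terminus is fully substituted), the alkenyl iodide being inert to the aryl Grignard reagent at low temperature.

Step 6
Reactants: 9 1-[(2Z)-3-iodo-2-methylbut-2-en-1-yl]-2,5-dimethoxy-3-methylbenzene
Product: 11 (2Z)-4-(2,5-dimethoxy-3-methylphenyl)-2,3-dimethylbut-2-enal, via alkenyllithium 10 (not isolated)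
Conditions: t-BuLi (2.1 equiv), Et2O, −78 °C; DMF, −78 → 0 °C; aq. NH4Cl
Reagents that add atoms: N,N-dimethylformamide, CN(C)C=O
Why: Iodine–lithium exchange with retention of the alkene geometry, then formylation of the configurationally stable alkenyllithium, so the formyl group ends cis to the arylmethyl group.

Step 7
Reactants: 12 ethyl (3S)-3-hydroxybutanoate
Product: 13 ethyl (3S)-3-(benzyloxy)butanoate
Conditions: benzyl 2,2,2-trichloroacetimidate, TfOH (cat.), CH2Cl2–cyclohexane, rt
Reagents that add atoms: benzyl 2,2,2-trichloroacetimidate, N=C(OCc1ccccc1)C(Cl)(Cl)Cl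
Why: Acid-catalysed O-benzylation with the imidate avoids base, so neither β-elimination nor loss of configuration is expected.

Step 8
Reactants: 13 ethyl (3S)-3-(benzyloxy)butanoate
Product: 14 (3S)-3-(benzyloxy)-N-methoxy-N-methylbutanamide
Conditions: MeNHOMe·HCl, i-PrMgCl, THF, −20 °C
Reagents that add atoms: N,O-dimethylhydroxylamine hydrochloride, CNOC.Cl
Why: Aminolysis of the ester by the magnesium amide of N,O-dimethylhydroxylamine.

Step 9
Reactants: 14 (3S)-3-(benzyloxy)-N-methoxy-N-methylbutanamide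
Product: 15 (4S)-4-(benzyloxy)pentan-2-one
Conditions: MeMgBr, THF, 0 °C
Reagents that add atoms: methylmagnesium bromide, C[Mg]Br
Why: Ketone synthesis from the N-methoxy-N-methylamide, in which the magnesium chelate of the tetrahedral adduct prevents a second addition.

Step 10
Reactants: 15 (4S)-4-(benzyloxy)pentan-2-one; 11 (2Z)-4-(2,5-dimethoxy-3-methylphenyl)-2,3-dimethylbut-2-enal
Product: 17 (2S,6R,7Z)-2-(benzyloxy)-9-(2,5-dimethoxy-3-methylphenyl)-6-hydroxy-7,8-dimethylnon-7-en-4-one, via dibutylboron enolate 16 (not isolated)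
Conditions: n-Bu2BOTf, i-Pr2NEt, Et2O, −78 °C; then 11, −78 → −20 °C; H2O2, MeOH, pH 7 buffer, 0 °C
Reagents that add atoms: none
Why: Boron aldol addition of the methyl-side enolate, in which the β-benzyloxy stereocentre should direct the new carbinol by 1,5-anti induction to the (6R) configuration, the minor diastereomer being separable by chromatography.

Step 11
Reactants: 17 (2S,6R,7Z)-2-(benzyloxy)-9-(2,5-dimethoxy-3-methylphenyl)-6-hydroxy-7,8-dimethylnon-7-en-4-one
Product: 18 (2S,6R,7Z)-2-(benzyloxy)-9-(2,5-dimethoxy-3-methylphenyl)-7,8-dimethyl-4-oxonon-7-en-6-yl 2-(diethoxyphosphoryl)acetate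
Conditions: (EtO)2P(O)CH2CO2H, DCC, DMAP (cat.), CH2Cl2, 0 °C → rt
Reagents that add atoms: 2-(diethoxyphosphoryl)acetic acid, CCOP(=O)(CC(=O)O)OCC
Why: Steglich esterification of the secondary allylic alcohol under neutral conditions that should not dehydrate the β-hydroxy ketone.

Step 12
Reactants: 18 (2S,6R,7Z)-2-(benzyloxy)-9-(2,5-dimethoxy-3-methylphenyl)-7,8-dimethyl-4-oxonon-7-en-6-yl 2-(diethoxyphosphoryl)acetate
Product: 19 (6R)-4-[(2S)-2-(benzyloxy)propyl]-6-[(2Z)-4-(2,5-dimethoxy-3-methylphenyl)-3-methylbut-2-en-2-yl]-5,6-dihydro-2H-pyran-2-one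
Conditions: LiCl, i-Pr2NEt, MeCN, rt
Reagents that add atoms: none
Why: Intramolecular Horner–Wadsworth–Emmons olefination of the ketone under mild LiCl/amine conditions closes the six-membered unsaturated lactone, the weak base being chosen to avoid β-elimination of the acyloxy ketone.

Step 13
Reactants: 19 (6R)-4-[(2S)-2-(benzyloxy)propyl]-6-[(2Z)-4-(2,5-dimethoxy-3-methylphenyl)-3-methylbut-2-en-2-yl]-5,6-dihydro-2H-pyran-2-one
Product: 21 (4R,6R)-4-[(2S)-2-(benzyloxy)propyl]-4-methyl-6-[(2Z)-4-(2,5-dimethoxy-3-methylphenyl)-3-methylbut-2-en-2-yl]oxan-2-one, via trimethylsilyl ketene acetal 20 (not isolated)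
Conditions: Me2CuLi (from MeLi, CuI), TMSCl, THF–Et2O, −78 → −30 °C; aq. NH4Cl
Reagents that add atoms: lithium dimethylcuprate, [Li+].C[Cu-]C
Why: TMSCl-accelerated cuprate conjugate addition, in which axial attack anti to the pseudo-equatorial C-6 alkenyl group should place the new methyl trans to it and leave the benzyloxypropyl arm cis to the alkenyl group at the new quaternary C-4; the trimethylsilyl ketene acetal formed in the flask is hydrolysed to the lactone on aqueous work-up.

Step 14
Reactants: 21 (4R,6R)-4-[(2S)-2-(benzyloxy)propyl]-4-methyl-6-[(2Z)-4-(2,5-dimethoxy-3-methylphenyl)-3-methylbut-2-en-2-yl]oxan-2-one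
Product: 24 (1S,2R,6S)-6-[(2S)-2-(benzyloxy)propyl]-2-[(2,5-dimethoxy-3-methylphenyl)methyl]-2,3,6-trimethylcyclohex-3-ene-1-carboxylic acid, via tert-butyldimethylsilyl ketene acetal 22 (not isolated), via tert-butyldimethylsilyl ester 23 (not isolated)
Conditions: LiN(i-Pr)2, TBSCl, THF–HMPA, −78 °C → rt; PhMe, 110 °C; then 1 M HCl, THF, rt
Reagents that add atoms: none
Why: Kinetic deprotonation at C-3 with in situ O-silylation by TBSCl in THF–HMPA gives the cyclic tert-butyldimethylsilyl ketene acetal 22, which on heating should undergo a concerted suprafacial [3,3]-sigmatropic shift (Ireland–Claisen rearrangement in its lactone ring-contraction form, the closest known reaction type), C-3 bonding to the tetrasubstituted alkene terminus while the ring C-6–O bond breaks. Ring B closes in this step as a ring contraction: the new six-membered carbocycle consists of lactone C-3 to C-6 and the two alkene carbons, and because ketene acetal and allyl unit are tied through C-4 and C-5 the shift can only pass through a bicyclo[2.2.2]-like boat transition state. The new CH centre (C-1 of 24) is controlled by the ring-fixed ketene acetal geometry and by suprafacial transfer of the C-6 configuration of 21; the new quaternary centre (C-2) is controlled by the (Z)-alkene geometry, which puts the arylmethyl group trans and the methyl group cis to the carboxyl group. Their sense relative to the existing quaternary carbon follows from the cis relationship of the alkenyl and benzyloxypropyl groups in 21, so the carboxyl group should end cis to both ring methyl groups. The step needs O- rather than C-silylation and a shift that outruns ionisation or elimination at the allylic C–O bond; the bulky silyl chloride in the presence of HMPA should react at oxygen, the tert-butyldimethylsilyl ketene acetal is robust enough to be freed from salts and heated in toluene, and the benzyl and aryl ethers are inert.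

Step 15
Reactants: 24 (1S,2R,6S)-6-[(2S)-2-(benzyloxy)propyl]-2-[(2,5-dimethoxy-3-methylphenyl)methyl]-2,3,6-trimethylcyclohex-3-ene-1-carboxylic acid
Product: 25 [(1S,2R,6S)-6-[(2S)-2-(benzyloxy)propyl]-2-[(2,5-dimethoxy-3-methylphenyl)methyl]-2,3,6-trimethylcyclohex-3-en-1-yl]methanol
Conditions: LiAlH4, THF, 0 °C → reflux
Reagents that add atoms: none
Why: Hydride reduction of the hindered carboxylic acid to the primary alcohol, which does not touch the ring stereocentres.

Step 16
Reactants: 25 [(1S,2R,6S)-6-[(2S)-2-(benzyloxy)propyl]-2-[(2,5-dimethoxy-3-methylphenyl)methyl]-2,3,6-trimethylcyclohex-3-en-1-yl]methanol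
Product: 26 [(1S,2S,3S,6S)-6-[(2S)-2-(benzyloxy)propyl]-2-[(2,5-dimethoxy-3-methylphenyl)methyl]-2,3,6-trimethylcyclohexyl]methanol
Conditions: [Ir(cod)(PCy3)(py)]PF6 (5 mol%), H2 (1 atm), CH2Cl2, rt
Reagents that add atoms: none
Why: Hydroxyl-directed homogeneous hydrogenation, in which the cationic iridium centre bound to the CH2OH group should deliver hydrogen to the alkene face cis to it, so that the C-3 hydrogen ends cis and the C-3 methyl trans to the hydroxymethyl group.

Step 17
Reactants: 26 [(1S,2S,3S,6S)-6-[(2S)-2-(benzyloxy)propyl]-2-[(2,5-dimethoxy-3-methylphenyl)methyl]-2,3,6-trimethylcyclohexyl]methanol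
Product: 27 (2S)-1-[(1S,2S,3S,4S)-3-[(2,5-dimethoxy-3-methylphenyl)methyl]-2-(hydroxymethyl)-1,3,4-trimethylcyclohexyl]propan-2-ol
Conditions: H2 (1 atm), Pd(OH)2/C, EtOAc–MeOH, rt
Reagents that add atoms: none
Why: Hydrogenolysis of the benzyl ether, with nothing else in the molecule reducible under these conditions.

Step 18
Reactants: 27 (2S)-1-[(1S,2S,3S,4S)-3-[(2,5-dimethoxy-3-methylphenyl)methyl]-2-(hydroxymethyl)-1,3,4-trimethylcyclohexyl]propan-2-ol
Product: 28 (1S,2S,3S,6S)-2-[(2,5-dimethoxy-3-methylphenyl)methyl]-2,3,6-trimethyl-6-(2-oxopropyl)cyclohexane-1-carbaldehyde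
Conditions: Dess–Martin periodinane (2.5 equiv), CH2Cl2, 0 °C → rt
Reagents that add atoms: none
Why: Dess–Martin oxidation of both alcohols to the 1,5-keto aldehyde under conditions that should not epimerise the hindered aldehyde α-centre.

Step 19
Reactants: 28 (1S,2S,3S,6S)-2-[(2,5-dimethoxy-3-methylphenyl)methyl]-2,3,6-trimethyl-6-(2-oxopropyl)cyclohexane-1-carbaldehyde
Product: 30 5α-[(2,5-dimethoxy-3-methylphenyl)methyl]-5β,6α,8aβ-trimethyl-4aα,5,6,7,8,8a-hexahydronaphthalen-2(1H)-one (trans-fused), via aldol adduct 29 (not isolated)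
Conditions: KOH, MeOH, 0 °C → rt
Reagents that add atoms: none
Why: Intramolecular aldol condensation in which the methyl-side enolate attacks the aldehyde in a 6-(enolendo)-exo-trig closure, the only six-membered mode available, and dehydration gives the ring A enone with the trans ring fusion already set by the trans aldehyde and oxopropyl groups.

Step 20
Reactants: 30 5α-[(2,5-dimethoxy-3-methylphenyl)methyl]-5β,6α,8aβ-trimethyl-4aα,5,6,7,8,8a-hexahydronaphthalen-2(1H)-one
Product: 32 1-allyl-5α-[(2,5-dimethoxy-3-methylphenyl)methyl]-5β,6α,8aβ-trimethyl-4aα,5,6,7,8,8a-hexahydronaphthalen-2(1H)-one (C-1 epimers), via lithium dienolate 31 (not isolated)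
Conditions: LiN(i-Pr)2, THF, −78 °C; allyl bromide, DMPU, −78 → 0 °C
Reagents that add atoms: allyl bromide, C=CCBr
Why: Kinetic α′-deprotonation of the enone at C-1 and allylation of the cross-conjugated enolate, the enone fixing the regiochemistry, while the C-1 configuration is corrected in step 21.

Step 21
Reactants: 32 1-allyl-5α-[(2,5-dimethoxy-3-methylphenyl)methyl]-5β,6α,8aβ-trimethyl-4aα,5,6,7,8,8a-hexahydronaphthalen-2(1H)-one (C-1 epimers)
Product: 34 (1S,4aR,5S,6S,8aR)-1-allyl-5-[(2,5-dimethoxy-3-methylphenyl)methyl]-5,6,8a-trimethyloctahydronaphthalen-2(1H)-one, via unequilibrated allyl ketone 33 (not isolated)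
Conditions: [(Ph3P)CuH]6, PhH, H2O (2 equiv), rt; then NaOMe (cat.), MeOH, rt
Reagents that add atoms: none
Why: Copper hydride conjugate reduction of the enone leaves the terminal alkene untouched, and base equilibration of the enolisable C-1 centre should favour the equatorial allyl group cis to the C8a methyl.

Step 22
Reactants: 34 (1S,4aR,5S,6S,8aR)-1-allyl-5-[(2,5-dimethoxy-3-methylphenyl)methyl]-5,6,8a-trimethyloctahydronaphthalen-2(1H)-one
Product: 36 (1S,4aR,5S,6S,8aR)-5-[(2,5-dimethoxy-3-methylphenyl)methyl]-1-(3-hydroxypropyl)-5,6,8a-trimethyloctahydronaphthalen-2(1H)-one, via alkyl catechol boronate 35 (not isolated)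
Conditions: catecholborane, RhCl(PPh3)3 (3 mol%), THF, rt; then NaOH, H2O2, 0 °C
Reagents that add atoms: hydrogen peroxide, OO
Why: Rhodium-catalysed anti-Markovnikov hydroboration of the terminal alkene, in which the catalysed alkene addition should outpace ketone reduction, followed by oxidation of the C–B bond.

Step 23
Reactants: 36 (1S,4aR,5S,6S,8aR)-5-[(2,5-dimethoxy-3-methylphenyl)methyl]-1-(3-hydroxypropyl)-5,6,8a-trimethyloctahydronaphthalen-2(1H)-one
Product: 37 3-[(1S,4aR,5S,6S,8aR)-5-[(2,5-dimethoxy-3-methylphenyl)methyl]-5,6,8a-trimethyl-2-oxodecahydronaphthalen-1-yl]propanoic acid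
Conditions: TEMPO (20 mol%), PhI(OAc)2 (2.5 equiv), MeCN–H2O, rt
Reagents that add atoms: water, O
Why: Nitroxyl-catalysed oxidation of the primary alcohol through the aldehyde hydrate to the carboxylic acid, which leaves the ketone and the dimethoxyarene untouched.

Step 24
Reactants: 37 3-[(1S,4aR,5S,6S,8aR)-5-[(2,5-dimethoxy-3-methylphenyl)methyl]-5,6,8a-trimethyl-2-oxodecahydronaphthalen-1-yl]propanoic acid
Product: 38 3-[(1S,4aR,5S,6S,8aR)-5-[(2,5-dihydroxy-3-methylphenyl)methyl]-5,6,8a-trimethyl-2-oxodecahydronaphthalen-1-yl]propanoic acid (CNP0167047.1)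
Conditions: BBr3 (6 equiv), CH2Cl2, −78 → 0 °C; then H2O, under argon
Reagents that add atoms: none
Why: Lewis acid cleavage of both aryl methyl ethers to the hydroquinone; the C-1 centre is already the thermodynamic epimer, so acid-induced enolisation should not change it.

**Compound list**

1 | 4-methoxy-2-methylphenol | Cc1cc(OC)ccc1O | starting material
2 | 2-bromo-4-methoxy-6-methylphenol | Cc1cc(OC)cc(Br)c1O | intermediate
3 | 1-bromo-2,5-dimethoxy-3-methylbenzene | Cc1cc(OC)cc(Br)c1OC | intermediate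
4 | but-2-yn-1-ol | CC#CCO | starting material
5 | 3,4-dimethyl-2,5-dihydro-1,2-oxamagnesole (cyclic alkenylmagnesium alkoxide, not isolated) | CC1=C(C)[Mg]OC1 | intermediate
6 | (2Z)-3-iodo-2-methylbut-2-en-1-ol | OC/C(C)=C(/C)I | intermediate
7 | (2Z)-1-bromo-3-iodo-2-methylbut-2-ene | BrC/C(C)=C(/C)I | intermediate
8 | (2,5-dimethoxy-3-methylphenyl)magnesium bromide (not isolated) | Cc1cc(OC)cc([Mg]Br)c1OC | intermediate
9 | 1-[(2Z)-3-iodo-2-methylbut-2-en-1-yl]-2,5-dimethoxy-3-methylbenzene | I/C(C)=C(/C)Cc1cc(OC)cc(C)c1OC | intermediate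
10 | alkenyllithium from 9, lithium cis to the arylmethyl group (not isolated) | [Li]/C(C)=C(/C)Cc1cc(OC)cc(C)c1OC | intermediate
11 | (2Z)-4-(2,5-dimethoxy-3-methylphenyl)-2,3-dimethylbut-2-enal | O=C/C(C)=C(/C)Cc1cc(OC)cc(C)c1OC | intermediate
12 | ethyl (3S)-3-hydroxybutanoate | C[C@H](O)CC(=O)OCC | starting material
13 | ethyl (3S)-3-(benzyloxy)butanoate | C[C@H](OCc1ccccc1)CC(=O)OCC | intermediate
14 | (3S)-3-(benzyloxy)-N-methoxy-N-methylbutanamide | C[C@H](OCc1ccccc1)CC(=O)N(C)OC | intermediate
15 | (4S)-4-(benzyloxy)pentan-2-one | C[C@H](OCc1ccccc1)CC(C)=O | intermediate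
16 | (4S)-4-(benzyloxy)pent-1-en-2-yl dibutylborinate (boron enolate, not isolated) | C=C(OB(CCCC)CCCC)C[C@H](C)OCc1ccccc1 | intermediate
17 | (2S,6R,7Z)-2-(benzyloxy)-9-(2,5-dimethoxy-3-methylphenyl)-6-hydroxy-7,8-dimethylnon-7-en-4-one | C[C@H](OCc1ccccc1)CC(=O)C[C@@H](O)/C(C)=C(/C)Cc2cc(OC)cc(C)c2OC | intermediate
18 | (2S,6R,7Z)-2-(benzyloxy)-9-(2,5-dimethoxy-3-methylphenyl)-7,8-dimethyl-4-oxonon-7-en-6-yl 2-(diethoxyphosphoryl)acetate | C[C@H](OCc1ccccc1)CC(=O)C[C@@H](OC(=O)CP(=O)(OCC)OCC)/C(C)=C(/C)Cc2cc(OC)cc(C)c2OC | intermediate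
19 | (6R)-4-[(2S)-2-(benzyloxy)propyl]-6-[(2Z)-4-(2,5-dimethoxy-3-methylphenyl)-3-methylbut-2-en-2-yl]-5,6-dihydro-2H-pyran-2-one | O=C1C=C(C[C@H](C)OCc2ccccc2)C[C@@H](O1)/C(C)=C(/C)Cc3cc(OC)cc(C)c3OC | intermediate
20 | cyclic trimethylsilyl ketene acetal of lactone 21 (not isolated) | C[Si](C)(C)OC1=C[C@](C)(C[C@H](C)OCc2ccccc2)C[C@@H](O1)/C(C)=C(/C)Cc3cc(OC)cc(C)c3OC | intermediate
21 | (4R,6R)-4-[(2S)-2-(benzyloxy)propyl]-4-methyl-6-[(2Z)-4-(2,5-dimethoxy-3-methylphenyl)-3-methylbut-2-en-2-yl]oxan-2-one (alkenyl and benzyloxypropyl groups cis; key-step precursor) | O=C1C[C@](C)(C[C@H](C)OCc2ccccc2)C[C@@H](O1)/C(C)=C(/C)Cc3cc(OC)cc(C)c3OC | intermediate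
22 | cyclic tert-butyldimethylsilyl ketene acetal of lactone 21 (not isolated) | CC(C)(C)[Si](C)(C)OC1=C[C@](C)(C[C@H](C)OCc2ccccc2)C[C@@H](O1)/C(C)=C(/C)Cc3cc(OC)cc(C)c3OC | intermediate
23 | tert-butyldimethylsilyl ester of acid 24 (not isolated) | COc1cc(C)c(OC)c(c1)C[C@]2(C)[C@@H](C(=O)O[Si](C)(C)C(C)(C)C)[C@](C)(C[C@H](C)OCc3ccccc3)CC=C2C | intermediate
24 | (1S,2R,6S)-6-[(2S)-2-(benzyloxy)propyl]-2-[(2,5-dimethoxy-3-methylphenyl)methyl]-2,3,6-trimethylcyclohex-3-ene-1-carboxylic acid (CO2H cis to the C-2 and C-6 methyl groups; key-step product) | COc1cc(C)c(OC)c(c1)C[C@]2(C)[C@@H](C(=O)O)[C@](C)(C[C@H](C)OCc3ccccc3)CC=C2C | intermediate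
25 | [(1S,2R,6S)-6-[(2S)-2-(benzyloxy)propyl]-2-[(2,5-dimethoxy-3-methylphenyl)methyl]-2,3,6-trimethylcyclohex-3-en-1-yl]methanol | COc1cc(C)c(OC)c(c1)C[C@]2(C)[C@@H](CO)[C@](C)(C[C@H](C)OCc3ccccc3)CC=C2C | intermediate
26 | [(1S,2S,3S,6S)-6-[(2S)-2-(benzyloxy)propyl]-2-[(2,5-dimethoxy-3-methylphenyl)methyl]-2,3,6-trimethylcyclohexyl]methanol (C-3 methyl trans to CH2OH) | COc1cc(C)c(OC)c(c1)C[C@]2(C)[C@@H](CO)[C@](C)(C[C@H](C)OCc3ccccc3)CC[C@@H]2C | intermediate
27 | (2S)-1-[(1S,2S,3S,4S)-3-[(2,5-dimethoxy-3-methylphenyl)methyl]-2-(hydroxymethyl)-1,3,4-trimethylcyclohexyl]propan-2-ol | COc1cc(C)c(OC)c(c1)C[C@]2(C)[C@@H](CO)[C@](C)(C[C@H](C)O)CC[C@@H]2C | intermediate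
28 | (1S,2S,3S,6S)-2-[(2,5-dimethoxy-3-methylphenyl)methyl]-2,3,6-trimethyl-6-(2-oxopropyl)cyclohexane-1-carbaldehyde | COc1cc(C)c(OC)c(c1)C[C@]2(C)[C@@H](C=O)[C@](C)(CC(C)=O)CC[C@@H]2C | intermediate
29 | 5α-[(2,5-dimethoxy-3-methylphenyl)methyl]-4-hydroxy-5β,6α,8aβ-trimethyl-4aα-octahydronaphthalen-2(1H)-one (aldol adduct, C-4 epimers, not isolated) | COc1cc(C)c(OC)c(c1)C[C@]2(C)[C@H]3C(O)CC(=O)C[C@]3(C)CC[C@@H]2C | intermediate
30 | 5α-[(2,5-dimethoxy-3-methylphenyl)methyl]-5β,6α,8aβ-trimethyl-4aα,5,6,7,8,8a-hexahydronaphthalen-2(1H)-one | COc1cc(C)c(OC)c(c1)C[C@]2(C)[C@H]3C=CC(=O)C[C@]3(C)CC[C@@H]2C | intermediate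
31 | lithium cross-conjugated dienolate of 30 (not isolated) | COc1cc(C)c(OC)c(c1)C[C@]2(C)[C@H]3C=CC(O[Li])=C[C@]3(C)CC[C@@H]2C | intermediate
32 | 1-allyl-5α-[(2,5-dimethoxy-3-methylphenyl)methyl]-5β,6α,8aβ-trimethyl-4aα,5,6,7,8,8a-hexahydronaphthalen-2(1H)-one (C-1 epimers) | COc1cc(C)c(OC)c(c1)C[C@]2(C)[C@H]3C=CC(=O)C(CC=C)[C@]3(C)CC[C@@H]2C | intermediate
33 | 1-allyl-5α-[(2,5-dimethoxy-3-methylphenyl)methyl]-5β,6α,8aβ-trimethyl-4aα-octahydronaphthalen-2(1H)-one (C-1 epimers, not isolated) | COc1cc(C)c(OC)c(c1)C[C@]2(C)[C@H]3CCC(=O)C(CC=C)[C@]3(C)CC[C@@H]2C | intermediate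
34 | (1S,4aR,5S,6S,8aR)-1-allyl-5-[(2,5-dimethoxy-3-methylphenyl)methyl]-5,6,8a-trimethyloctahydronaphthalen-2(1H)-one (1β-allyl, equatorial) | COc1cc(C)c(OC)c(c1)C[C@]2(C)[C@H]3CCC(=O)[C@@H](CC=C)[C@]3(C)CC[C@@H]2C | intermediate
35 | (1S,4aR,5S,6S,8aR)-1-[3-(1,3,2-benzodioxaborol-2-yl)propyl]-5-[(2,5-dimethoxy-3-methylphenyl)methyl]-5,6,8a-trimethyloctahydronaphthalen-2(1H)-one (not isolated) | COc1cc(C)c(OC)c(c1)C[C@]2(C)[C@H]3CCC(=O)[C@@H](CCCB4Oc5ccccc5O4)[C@]3(C)CC[C@@H]2C | intermediate
36 | (1S,4aR,5S,6S,8aR)-5-[(2,5-dimethoxy-3-methylphenyl)methyl]-1-(3-hydroxypropyl)-5,6,8a-trimethyloctahydronaphthalen-2(1H)-one | COc1cc(C)c(OC)c(c1)C[C@]2(C)[C@H]3CCC(=O)[C@@H](CCCO)[C@]3(C)CC[C@@H]2C | intermediate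
37 | 3-[(1S,4aR,5S,6S,8aR)-5-[(2,5-dimethoxy-3-methylphenyl)methyl]-5,6,8a-trimethyl-2-oxodecahydronaphthalen-1-yl]propanoic acid | COc1cc(C)c(OC)c(c1)C[C@]2(C)[C@H]3CCC(=O)[C@@H](CCC(=O)O)[C@]3(C)CC[C@@H]2C | intermediate
38 | 3-[(1S,4aR,5S,6S,8aR)-5-[(2,5-dihydroxy-3-methylphenyl)methyl]-5,6,8a-trimethyl-2-oxodecahydronaphthalen-1-yl]propanoic acid (CNP0167047.1) | Cc1cc(O)cc(C[C@]2(C)[C@H]3CCC(=O)[C@@H](CCC(=O)O)[C@]3(C)CC[C@@H]2C)c1O | target

**Step count**

Total: 24 steps. Longest linear sequence: 19 steps (from 1 or from 4 through steps 5, 6 and 10–24).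

**Steps most likely to fail**

1. Step 14 (ring contraction). The [3,3] shift is slowed by the tetrasubstituted terminus (the arylmethyl group sits over the lactone in the boat transition state). Incomplete or unselective enolisation–silylation next to the quaternary carbon (C-silylation, fragmentation of the lithium enolate) would then leave too little ketene acetal, and ionisation of the allylic C–O bond could compete during long heating. Fallback, from 19 back to 24: the rearranging species is reached by conjugate addition and enolate trapping in place of deprotonation. The Me2CuLi/TMSCl addition of step 13 is run on 19 and the trimethylsilyl ketene acetal 20 is not hydrolysed; copper salts are filtered off under argon, the solvent is changed to toluene and the solution is heated at 110 °C to give the trimethylsilyl ester F1, which dilute acid converts into 24.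

2. Step 16 (directed hydrogenation). Facial selectivity may be poor if the iridium centre cannot hold the hydroxyl group and the hindered trisubstituted alkene at once (the hydroxymethyl group must turn axial), or if the benzyl ether oxygen on the opposite face competes for the metal; hydrogen would then add from the α face. Fallback, from 24 back to 26: the reduction is moved to the acid stage and directed by a carboxamide, which binds more strongly and sits one atom closer to the ring. Acid 24 is treated with (COCl)2 and catalytic DMF to give the acid chloride F2, and pyrrolidine/Et3N gives the pyrrolidine amide F3. Hydrogenation with [Ir(cod)(PCy3)(py)]PF6 in CH2Cl2 should then give the saturated amide F4 with hydrogen delivered cis to the amide carbonyl. Reduction with LiH2NBH3 in THF returns alcohol 26.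

3. Step 13 (conjugate methylation). Addition to the β,β-disubstituted lactone may be sluggish, so that the cuprate instead attacks the allylic lactone C–O bond (substitution or reductive opening). Fallback, from 17 back to 21: the acceptor is doubly activated. Alcohol 17 is esterified with 3-oxo-3-[2-(trimethylsilyl)ethoxy]propanoic acid (DCC, DMAP) to the mixed malonate F5. Piperidinium acetate in refluxing benzene closes the ring by intramolecular Knoevenagel condensation to the alkylidene malonate lactone F6. Me2CuLi at −78 °C should add anti to the C-6 alkenyl group to give the methylated malonate lactone F7. Bu4NF in THF, then warming to 60 °C, removes the ester group (fluoride cleavage and decarboxylation) and returns lactone 21.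

Further compounds
F1 | step 14 | trimethylsilyl (1S,2R,6S)-6-[(2S)-2-(benzyloxy)propyl]-2-[(2,5-dimethoxy-3-methylphenyl)methyl]-2,3,6-trimethylcyclohex-3-ene-1-carboxylate | COc1cc(C)c(OC)c(c1)C[C@]2(C)[C@@H](C(=O)O[Si](C)(C)C)[C@](C)(C[C@H](C)OCc3ccccc3)CC=C2C
F2 | step 16 | (1S,2R,6S)-6-[(2S)-2-(benzyloxy)propyl]-2-[(2,5-dimethoxy-3-methylphenyl)methyl]-2,3,6-trimethylcyclohex-3-ene-1-carbonyl chloride | COc1cc(C)c(OC)c(c1)C[C@]2(C)[C@@H](C(=O)Cl)[C@](C)(C[C@H](C)OCc3ccccc3)CC=C2C
F3 | step 16 | pyrrolidine amide of acid 24 (ring configuration as in 24) | COc1cc(C)c(OC)c(c1)C[C@]2(C)[C@@H](C(=O)N3CCCC3)[C@](C)(C[C@H](C)OCc4ccccc4)CC=C2C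
F4 | step 16 | saturated pyrrolidine amide (ring configuration as in 26, C-3 methyl trans to the amide group) | COc1cc(C)c(OC)c(c1)C[C@]2(C)[C@@H](C(=O)N3CCCC3)[C@](C)(C[C@H](C)OCc4ccccc4)CC[C@@H]2C
F5 | step 13 | (2S,6R,7Z)-2-(benzyloxy)-9-(2,5-dimethoxy-3-methylphenyl)-7,8-dimethyl-4-oxonon-7-en-6-yl 2-(trimethylsilyl)ethyl propanedioate | C[C@H](OCc1ccccc1)CC(=O)C[C@@H](OC(=O)CC(=O)OCC[Si](C)(C)C)/C(C)=C(/C)Cc2cc(OC)cc(C)c2OC
F6 | step 13 | 2-(trimethylsilyl)ethyl (6R)-4-[(2S)-2-(benzyloxy)propyl]-6-[(2Z)-4-(2,5-dimethoxy-3-methylphenyl)-3-methylbut-2-en-2-yl]-2-oxo-5,6-dihydro-2H-pyran-3-carboxylate | O=C1C(C(=O)OCC[Si](C)(C)C)=C(C[C@H](C)OCc2ccccc2)C[C@@H](O1)/C(C)=C(/C)Cc3cc(OC)cc(C)c3OC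
F7 | step 13 | 2-(trimethylsilyl)ethyl ester of the 3-carboxy derivative of lactone 21 (C-3 epimers; C-4 and C-6 as in 21) | O=C1C(C(=O)OCC[Si](C)(C)C)[C@](C)(C[C@H](C)OCc2ccccc2)C[C@@H](O1)/C(C)=C(/C)Cc3cc(OC)cc(C)c3OC
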